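**Remark on the chemistry:** lignan numbering is used (C7–C9: guaiacyl half of the furofuran; C7'–C9': syringyl half; C7''–C9'': arylglycerol chain). The SMILES is read as the all-exo (7S,8R,7'S,8'R) furofuran carrying an erythro (7''S,8''R) arylglycerol 8''-O-4' ether.

## Retrosynthetic overview

1. Hedyotol C ⇒ (debenzylation) ⇒ erythro side chain built on the syringyl oxygen of a protected medioresinol: Evans syn-aldol of its aryloxyacetyl imide with O-benzylvanillin sets C8'', then Mitsunobu inversion at C7'' and reductive removal of the auxiliary.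
2. Furofuran ⇒ acyclic epoxy cinnamyl ether: the C8–C8' bond and the O9'–C7 bond are made in one pot by Cp2TiCl epoxide opening, 5-exo radical cyclisation and iodine-induced etherification. Ring B (O–C7'–C8'–C8–C9) closes first, ring A (O–C9'–C8'–C8–C7) second.
3. Enabling feature: in the 3,7-dioxabicyclo[3.3.0]octane, C8' carries the C9'H2–O arm (a latent terminal epoxide) and C7 is a benzylic carbon para to the guaiacyl oxygen. A C8' radical can therefore add across the C7=C8 styrene bond of a cinnamyl ether tethered through O–C9 to C7', and the C7 radical/cation so formed is captured by O9'.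
4. Only C7' of the core is set by a catalyst (Sharpless kinetic resolution of an aryl vinyl carbinol); C8', C8 and C7 are relayed from it in the key step.
5. Building blocks: syringaldehyde, O-benzylvanillin (used twice) and (S)-4-benzyloxazolidin-2-one.

Key step: step 8

## Route

Step 1
Reactants: 1 syringaldehyde
Product: 2 4-(allyloxy)-3,5-dimethoxybenzaldehyde
Conditions: allyl bromide, K2CO3, DMF, 50 °C
Reagents that add atoms: allyl bromide, C=CCBr
Why: Williamson O-alkylation of the phenoxide; the allyl ether should survive the Grignard, epoxidation, hydride-base and Cp2TiCl/I2 steps and can later be removed without touching a benzyl ether.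

Step 2
Reactants: 2 4-(allyloxy)-3,5-dimethoxybenzaldehyde
Product: 3 rac-1-[4-(allyloxy)-3,5-dimethoxyphenyl]prop-2-en-1-ol
Conditions: CH2=CHMgBr, THF, −78 to 0 °C; aq. NH4Cl
Reagents that add atoms: vinylmagnesium bromide, C=C[Mg]Br
Why: Grignard 1,2-addition to the aldehyde gives the aryl vinyl carbinol as a racemate, which is resolved in step 3.

Step 3
Reactants: 3 rac-1-[4-(allyloxy)-3,5-dimethoxyphenyl]prop-2-en-1-ol
Product: 4 (R)-[4-(allyloxy)-3,5-dimethoxyphenyl][(2S)-oxiran-2-yl]methanol (erythro)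
Conditions: Ti(OiPr)4 (cat.), D-(−)-diisopropyl tartrate (cat.), t-BuOOH (about 0.45 equiv), 4 Å molecular sieves, CH2Cl2, −20 °C
Reagents that add atoms: tert-butyl hydroperoxide, CC(C)(C)OO
Why: Sharpless kinetic resolution (Katsuki–Sharpless asymmetric epoxidation): with D-(−)-DIPT the (S)-carbinol should be epoxidised much faster than its enantiomer and from the face that gives the erythro product, so stopping below half conversion should give 4 with the C7' configuration of the target, while unreacted (R)-3 is removed by chromatography.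

Step 4
Reactants: 5 4-(benzyloxy)-3-methoxybenzaldehyde (O-benzylvanillin)
Product: 6 ethyl (E)-3-[4-(benzyloxy)-3-methoxyphenyl]prop-2-enoate
Conditions: (EtO)2P(O)CH2CO2Et, NaH, THF, 0 °C to rt
Reagents that add atoms: triethyl phosphonoacetate, CCOC(=O)CP(=O)(OCC)OCC
Why: Horner–Wadsworth–Emmons olefination of the aldehyde with the stabilised phosphonate anion, which should give the E-enoate.

Step 5
Reactants: 6 ethyl (E)-3-[4-(benzyloxy)-3-methoxyphenyl]prop-2-enoate
Product: 7 (E)-3-[4-(benzyloxy)-3-methoxyphenyl]prop-2-en-1-ol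
Conditions: i-Bu2AlH (2.2 equiv), CH2Cl2, −78 °C; aq. potassium sodium tartrate (KNaC4H4O6)
Reagents that add atoms: none
Why: 1,2-Reduction of the α,β-unsaturated ester to the allylic alcohol with i-Bu2AlH at low temperature, leaving the double-bond geometry and the benzyl ether intact.

Step 6
Reactants: 7 (E)-3-[4-(benzyloxy)-3-methoxyphenyl]prop-2-en-1-ol
Product: 8 (E)-1-(benzyloxy)-4-(3-bromoprop-1-en-1-yl)-2-methoxybenzene
Conditions: PBr3 (0.4 equiv), Et2O, 0 °C; used crude at once
Reagents that add atoms: phosphorus tribromide, BrP(Br)Br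
Why: Bromination of the allylic alcohol with PBr3, in which any allylic transposition converges on the same conjugated E-bromide; the ionisable bromide is used without purification.

Step 7
Reactants: 4 (R)-[4-(allyloxy)-3,5-dimethoxyphenyl][(2S)-oxiran-2-yl]methanol; 8 (E)-1-(benzyloxy)-4-(3-bromoprop-1-en-1-yl)-2-methoxybenzene
Product: 9 (2S)-2-[(R)-[4-(allyloxy)-3,5-dimethoxyphenyl]{[(E)-3-(4-benzyloxy-3-methoxyphenyl)prop-2-en-1-yl]oxy}methyl]oxirane
Conditions: NaH, Bu4NI (cat.), THF–DMF, 0 °C to rt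
Reagents that add atoms: none
Why: Williamson etherification of the sodium alkoxide of 4 with the reactive allylic bromide in aprotic medium, where Payne rearrangement of the epoxy alkoxide should be slower than alkylation; the C7'–O bond is not broken, so its configuration is kept.

Step 8
Reactants: 9 (2S)-2-[(R)-[4-(allyloxy)-3,5-dimethoxyphenyl]{[(E)-3-(4-benzyloxy-3-methoxyphenyl)prop-2-en-1-yl]oxy}methyl]oxirane
Product: 12 (1S,3aR,4S,6aR)-1-[4-(allyloxy)-3,5-dimethoxyphenyl]-4-[4-(benzyloxy)-3-methoxyphenyl]tetrahydro-1H,3H-furo[3,4-c]furan, via cyclised tetrahydrofuranyl benzylic radical 10 (not isolated), via benzylic iodide 11 (not isolated)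
Conditions: Cp2TiCl2 (2.5 equiv), Zn dust, THF, rt, giving Cp2TiCl (trivalent titanium), decanted and added slowly to 9 in THF, rt; then I2 (1.3 equiv), THF, rt to 40 °C; aq. NaH2PO4/Na2S2O3
Reagents that add atoms: none
Why: Cp2TiCl (trivalent titanium) opens the terminal epoxide of 9 by single-electron transfer at the more substituted carbon, giving the secondary C8' radical whose C9' oxygen is held as a tetravalent titanium alkoxide; this radical adds 5-exo-trig to C8 of the cinnamyl double bond (ring B, O–C7'–C8'–C8–C9), and the resulting C7 benzylic radical 10 is captured by a second Cp2TiCl and converted by I2 into benzylic iodide 11, whose ionisation (assisted by the para benzyloxy group, a quinone-methide-like cation) lets the alkoxide oxygen O9' close ring A (O–C9'–C8'–C8–C7) in a 5-exo-tet, SN1-type etherification. The closest known reaction type is the Nugent–RajanBabu reductive epoxide opening/radical cyclisation with iodine-induced radical–polar crossover, which is established for simpler 2,3-epoxypropyl cinnamyl ethers and delivers 2,6-diaryl furofurans. C8' and C8 are set in a chair-like Beckwith–Houk transition state with the C7' aryl group pseudo-equatorial, which should give the 7',8'-trans and 8',8-cis relationships, so both follow from the catalyst-set C7' centre while the epoxide stereocentre is erased as a planar radical. C7 is set in the second closure, where the aryl group should take the exo (convex) side of the forming cis-fused bicycle. The step needs regioselective epoxide opening (secured by the preference of trivalent titanium for the more substituted radical), cyclisation faster than reduction or β-elimination of the β-titanoxy radical (secured by the activated styrene acceptor and slow addition of Cp2TiCl) and 5-exo over 6-endo closure (secured by ring size and the benzylic stabilisation of the 5-exo radical). The twisted 4-allyloxy-3,5-dimethoxyphenyl group makes C7' a poor cation precursor, so this centre should not ionise under the iodine conditions.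

Step 9
Reactants: 12 (1S,3aR,4S,6aR)-1-[4-(allyloxy)-3,5-dimethoxyphenyl]-4-[4-(benzyloxy)-3-methoxyphenyl]tetrahydro-1H,3H-furo[3,4-c]furan
Product: 13 4-{(1S,3aR,4S,6aR)-4-[4-(benzyloxy)-3-methoxyphenyl]tetrahydro-1H,3H-furo[3,4-c]furan-1-yl}-2,6-dimethoxyphenol
Conditions: Pd(PPh3)4 (5 mol%), morpholine, THF, rt
Reagents that add atoms: none
Why: Tsuji–Trost-type deallylation: zerovalent palladium ionises the aryl allyl ether to a π-allyl complex that is intercepted by morpholine, leaving the benzyl ether and the furofuran untouched.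

Step 10
Reactants: 14 (S)-4-benzyloxazolidin-2-one
Product: 15 (S)-4-benzyl-3-(2-bromoacetyl)oxazolidin-2-one
Conditions: n-BuLi, THF, −78 °C; then BrCH2COBr, −78 °C
Reagents that add atoms: bromoacetyl bromide, BrCC(Br)=O
Why: N-Acylation of the lithiated oxazolidinone with the acid bromide at low temperature, a standard preparation of α-haloacetyl imides.

Step 11
Reactants: 13 4-{(1S,3aR,4S,6aR)-4-[4-(benzyloxy)-3-methoxyphenyl]tetrahydro-1H,3H-furo[3,4-c]furan-1-yl}-2,6-dimethoxyphenol; 15 (S)-4-benzyl-3-(2-bromoacetyl)oxazolidin-2-one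
Product: 16 (S)-4-benzyl-3-(2-{4-[(1S,3aR,4S,6aR)-4-(4-benzyloxy-3-methoxyphenyl)tetrahydro-1H,3H-furo[3,4-c]furan-1-yl]-2,6-dimethoxyphenoxy}acetyl)oxazolidin-2-one
Conditions: K2CO3, Bu4NI (cat.), acetone, rt
Reagents that add atoms: none
Why: Williamson O-alkylation: SN2 displacement at the α-bromo imide by the hindered syringyl phenoxide should be much faster than acyl transfer, and the mild carbonate base does not epimerise the furofuran.

Step 12
Reactants: 16 the aryloxyacetyl imide from step 11; 5 4-(benzyloxy)-3-methoxybenzaldehyde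
Product: 17 (S)-4-benzyl-3-[(2S,3R)-3-(4-benzyloxy-3-methoxyphenyl)-2-{4-[(1S,3aR,4S,6aR)-4-(4-benzyloxy-3-methoxyphenyl)tetrahydro-1H,3H-furo[3,4-c]furan-1-yl]-2,6-dimethoxyphenoxy}-3-hydroxypropanoyl]oxazolidin-2-one (syn adduct)
Conditions: Bu2BOTf (1.2 equiv), i-Pr2NEt (1.4 equiv), CH2Cl2, −78 to 0 °C; then 5, −78 to 0 °C; pH 7 buffer, MeOH, H2O2, 0 °C
Reagents that add atoms: none
Why: Evans syn-aldol reaction: the Z-dibutylboron enolate of the aryloxyacetyl imide reacts through a closed Zimmerman–Traxler transition state on the face opposite the auxiliary benzyl group, which should give the (2S,3R) syn adduct, fixing C8'' in its final configuration and C7'' as the threo epimer.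

Step 13
Reactants: 17 the (2S,3R) syn aldol adduct
Product: 18 (1S,2S)-3-[(S)-4-benzyl-2-oxooxazolidin-3-yl]-1-(4-benzyloxy-3-methoxyphenyl)-2-{4-[(1S,3aR,4S,6aR)-4-(4-benzyloxy-3-methoxyphenyl)tetrahydro-1H,3H-furo[3,4-c]furan-1-yl]-2,6-dimethoxyphenoxy}-3-oxopropyl 4-nitrobenzoate
Conditions: 4-nitrobenzoic acid, PPh3, DIAD, THF, 0 °C to rt
Reagents that add atoms: 4-nitrobenzoic acid, OC(=O)c1ccc(cc1)[N+](=O)[O-]
Why: Mitsunobu inversion: SN2 displacement of the benzylic oxyphosphonium ion by 4-nitrobenzoate inverts C7'' and converts the threo into the required erythro arrangement.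

Step 14
Reactants: 18 the inverted 4-nitrobenzoate
Product: 19 (1S,2R)-1-(4-benzyloxy-3-methoxyphenyl)-2-{4-[(1S,3aR,4S,6aR)-4-(4-benzyloxy-3-methoxyphenyl)tetrahydro-1H,3H-furo[3,4-c]furan-1-yl]-2,6-dimethoxyphenoxy}propane-1,3-diol (erythro; di-O-benzyl hedyotol C)
Conditions: LiBH4 (excess), THF–MeOH, 0 °C to rt
Reagents that add atoms: none
Why: Hydride reduction with LiBH4 cleaves the exocyclic imide carbonyl to the primary alcohol (releasing the auxiliary) and reduces off the 4-nitrobenzoate, without touching C7'' or C8''.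

Step 15
Reactants: 19 di-O-benzyl hedyotol C
Product: 20 hedyotol C
Conditions: H2 (1 atm), 10% Pd/C, EtOAc–MeOH, rt, stopped after uptake of two equivalents
Reagents that add atoms: none
Why: Hydrogenolysis of the two aryl benzyl ethers on palladium under neutral conditions, which should be faster than hydrogenolysis of the dialkyl benzylic ethers of the furofuran or of the C7'' benzylic alcohol.

## Compound list

1 | syringaldehyde (4-hydroxy-3,5-dimethoxybenzaldehyde) | COc1cc(C=O)cc(OC)c1O | starting material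
2 | 4-(allyloxy)-3,5-dimethoxybenzaldehyde | COc1cc(C=O)cc(OC)c1OCC=C | intermediate
3 | rac-1-[4-(allyloxy)-3,5-dimethoxyphenyl]prop-2-en-1-ol | COc1cc(cc(OC)c1OCC=C)C(O)C=C | intermediate
4 | (R)-[4-(allyloxy)-3,5-dimethoxyphenyl][(2S)-oxiran-2-yl]methanol (erythro) | COc1cc(cc(OC)c1OCC=C)[C@@H](O)[C@@H]1CO1 | intermediate
5 | 4-(benzyloxy)-3-methoxybenzaldehyde (O-benzylvanillin) | COc1cc(C=O)ccc1OCc1ccccc1 | starting material
6 | ethyl (E)-3-[4-(benzyloxy)-3-methoxyphenyl]prop-2-enoate | CCOC(=O)/C=C/c1ccc(OCc2ccccc2)c(OC)c1 | intermediate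
7 | (E)-3-[4-(benzyloxy)-3-methoxyphenyl]prop-2-en-1-ol | OC/C=C/c1ccc(OCc2ccccc2)c(OC)c1 | intermediate
8 | (E)-1-(benzyloxy)-4-(3-bromoprop-1-en-1-yl)-2-methoxybenzene | BrC/C=C/c1ccc(OCc2ccccc2)c(OC)c1 | intermediate
9 | (2S)-2-[(R)-[4-(allyloxy)-3,5-dimethoxyphenyl]{[(E)-3-(4-benzyloxy-3-methoxyphenyl)prop-2-en-1-yl]oxy}methyl]oxirane | COc1cc(cc(OC)c1OCC=C)[C@@H](OC/C=C/c1ccc(OCc2ccccc2)c(OC)c1)[C@@H]1CO1 | intermediate
10 | C7 benzylic radical after 5-exo cyclisation: 2-aryl-3-(titanoxymethyl)-4-(arylmethyl radical) tetrahydrofuran, 7',8'-trans, 8',8-cis, as its chlorobis(cyclopentadienyl) tetravalent titanium alkoxide | COc1cc(cc(OC)c1OCC=C)[C@H]1OC[C@H]([CH]c2ccc(OCc3ccccc3)c(OC)c2)[C@@H]1C[O-].[Ti+4].[Cl-].[cH-]1cccc1.[cH-]1cccc1 | intermediate (not isolated)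
11 | C7 benzylic iodide of the same tetrahydrofuran (C7 configuration undefined), as its chlorobis(cyclopentadienyl) tetravalent titanium alkoxide | COc1cc(cc(OC)c1OCC=C)[C@H]1OC[C@H](C(I)c2ccc(OCc3ccccc3)c(OC)c2)[C@@H]1C[O-].[Ti+4].[Cl-].[cH-]1cccc1.[cH-]1cccc1 | intermediate (not isolated)
12 | (1S,3aR,4S,6aR)-1-[4-(allyloxy)-3,5-dimethoxyphenyl]-4-[4-(benzyloxy)-3-methoxyphenyl]tetrahydro-1H,3H-furo[3,4-c]furan (all-exo; 7S,8R,7'S,8'R) | COc1cc([C@H]2OC[C@H]3[C@@H]2CO[C@@H]3c2cc(OC)c(OCC=C)c(OC)c2)ccc1OCc1ccccc1 | intermediate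
13 | 4-{(1S,3aR,4S,6aR)-4-[4-(benzyloxy)-3-methoxyphenyl]tetrahydro-1H,3H-furo[3,4-c]furan-1-yl}-2,6-dimethoxyphenol (medioresinol benzylated on the guaiacyl oxygen) | COc1cc([C@H]2OC[C@H]3[C@@H]2CO[C@@H]3c2cc(OC)c(O)c(OC)c2)ccc1OCc1ccccc1 | intermediate
14 | (S)-4-benzyloxazolidin-2-one | O=C1N[C@@H](Cc2ccccc2)CO1 | starting material
15 | (S)-4-benzyl-3-(2-bromoacetyl)oxazolidin-2-one | BrCC(=O)N1[C@@H](Cc2ccccc2)COC1=O | intermediate
16 | (S)-4-benzyl-3-(2-{4-[(1S,3aR,4S,6aR)-4-(4-benzyloxy-3-methoxyphenyl)tetrahydro-1H,3H-furo[3,4-c]furan-1-yl]-2,6-dimethoxyphenoxy}acetyl)oxazolidin-2-one | COc1cc([C@H]2OC[C@H]3[C@@H]2CO[C@@H]3c2cc(OC)c(OCC(=O)N4[C@@H](Cc5ccccc5)COC4=O)c(OC)c2)ccc1OCc1ccccc1 | intermediate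
17 | (2S,3R) syn aldol adduct: (S)-4-benzyl-3-[(2S,3R)-3-(4-benzyloxy-3-methoxyphenyl)-2-(aryloxy)-3-hydroxypropanoyl]oxazolidin-2-one, aryloxy = the furofuran-bearing 2,6-dimethoxyphenoxy group of 16 | COc1cc([C@H]2OC[C@H]3[C@@H]2CO[C@@H]3c2cc(OC)c(O[C@H](C(=O)N4[C@@H](Cc5ccccc5)COC4=O)[C@H](O)c4ccc(OCc5ccccc5)c(OC)c4)c(OC)c2)ccc1OCc1ccccc1 | intermediate
18 | (2S,3S) 4-nitrobenzoate of the C7''-inverted adduct (erythro arrangement, auxiliary still attached) | COc1cc([C@H]2OC[C@H]3[C@@H]2CO[C@@H]3c2cc(OC)c(O[C@H](C(=O)N4[C@@H](Cc5ccccc5)COC4=O)[C@@H](OC(=O)c4ccc(cc4)[N+](=O)[O-])c4ccc(OCc5ccccc5)c(OC)c4)c(OC)c2)ccc1OCc1ccccc1 | intermediate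
19 | (1S,2R)-1-(4-benzyloxy-3-methoxyphenyl)-2-{4-[(1S,3aR,4S,6aR)-4-(4-benzyloxy-3-methoxyphenyl)tetrahydro-1H,3H-furo[3,4-c]furan-1-yl]-2,6-dimethoxyphenoxy}propane-1,3-diol (erythro) | COc1cc([C@H]2OC[C@H]3[C@@H]2CO[C@@H]3c2cc(OC)c(O[C@H](CO)[C@@H](O)c4ccc(OCc5ccccc5)c(OC)c4)c(OC)c2)ccc1OCc1ccccc1 | intermediate
20 | hedyotol C: (1S,2R)-1-(4-hydroxy-3-methoxyphenyl)-2-{4-[(1S,3aR,4S,6aR)-4-(4-hydroxy-3-methoxyphenyl)tetrahydro-1H,3H-furo[3,4-c]furan-1-yl]-2,6-dimethoxyphenoxy}propane-1,3-diol | COc1cc([C@H]2OC[C@H]3[C@@H]2CO[C@@H]3c2cc(OC)c(O[C@H](CO)[C@@H](O)c3ccc(O)c(OC)c3)c(OC)c2)ccc1O | target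

## Step count and risks

Total steps: 15. Longest linear sequence: 11 steps (steps 1, 2, 3, 7, 8, 9, 11, 12, 13, 14, 15).

**Step 8 (key cascade).** The C7 benzylic radical or its organotitanium form may be quenched by hydrogen transfer before iodination, the β-titanoxy radical may undergo deoxygenative elimination, or the closure at C7 may show poor facial selectivity or acid-induced epimerisation. The fallback sets out from 9 and separates the two bond formations. Cp2TiCl alone (from Cp2TiCl2 and Zn, THF, rt) followed by an aqueous NaH2PO4 quench should give the monocyclic [(2S,3R,4R)-2-[4-(allyloxy)-3,5-dimethoxyphenyl]-4-[4-(benzyloxy)-3-methoxybenzyl]tetrahydrofuran-3-yl]methanol F1, in which the radical cyclisation has made the C8–C8' bond and the C7 radical has been reduced to CH2. Ring A is then closed in a separate oxidative cyclisation with DDQ (CH2Cl2, 4 Å molecular sieves, 0 °C): hydride abstraction from the para-benzyloxybenzyl CH2 gives the quinone-methide-type cation, which is trapped by the C9' hydroxyl. This returns to the route at 12.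

**Step 13 (Mitsunobu inversion).** The electron-rich benzylic oxyphosphonium ion may ionise, losing inversion fidelity, or β-elimination across C7''–C8'' may give the α-aryloxy cinnamoyl imide. The fallback sets out from 17 and inverts C7'' by oxidation and chelation-controlled reduction:
- LiBH4 (THF–MeOH, 0 °C) removes the auxiliary to give the threo (1R,2R)-diol F2.
- TBSCl/imidazole (DMF, 0 °C) silylates the primary hydroxyl selectively to give the silyl ether F3.
- Dess–Martin periodinane (NaHCO3-buffered CH2Cl2, 0 °C) oxidises the benzylic alcohol to the aryl ketone F4.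
- Zn(BH4)2 (Et2O, −30 °C) reduces F4 through the chelate between the ketone and the α-aryloxy oxygen, with hydride delivered past the C8'' hydrogen, which should give the erythro (1S,2R) alcohol F5.
- Bu4NF (THF, 0 °C) removes the silyl group and returns to the route at 19.

**Step 3 (Sharpless kinetic resolution).** The rate difference between the enantiomers may be too small, or titanium-mediated opening of the acid-sensitive benzylic epoxy alcohol during the long resolution may erode the enantiomeric purity at C7'. The fallback sets out from racemic 3 and separates resolution from epoxidation. Immobilised Candida antarctica lipase B with vinyl acetate (MTBE, 30 °C) should acylate the (R)-enantiomer (Kazlauskas rule) to the (R)-acetate F7 and leave (S)-1-[4-(allyloxy)-3,5-dimethoxyphenyl]prop-2-en-1-ol F6. After separation, F6 is epoxidised as a single enantiomer in the matched sense (Ti(OiPr)4, D-(−)-diisopropyl tartrate, t-BuOOH, CH2Cl2, −20 °C, short reaction time at full conversion). This returns to the route at 4.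

## Further compounds

F1 | step 8 | [(2S,3R,4R)-2-[4-(allyloxy)-3,5-dimethoxyphenyl]-4-[4-(benzyloxy)-3-methoxybenzyl]tetrahydrofuran-3-yl]methanol | COc1cc(cc(OC)c1OCC=C)[C@H]1OC[C@H](Cc2ccc(OCc3ccccc3)c(OC)c2)[C@@H]1CO
F2 | step 13 | (1R,2R)-1-(4-benzyloxy-3-methoxyphenyl)-2-{4-[(1S,3aR,4S,6aR)-4-(4-benzyloxy-3-methoxyphenyl)tetrahydro-1H,3H-furo[3,4-c]furan-1-yl]-2,6-dimethoxyphenoxy}propane-1,3-diol (threo) | COc1cc([C@H]2OC[C@H]3[C@@H]2CO[C@@H]3c2cc(OC)c(O[C@H](CO)[C@H](O)c4ccc(OCc5ccccc5)c(OC)c4)c(OC)c2)ccc1OCc1ccccc1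
F3 | step 13 | (1R,2R)-3-[(tert-butyldimethylsilyl)oxy] derivative of F2 (primary silyl ether, threo) | COc1cc([C@H]2OC[C@H]3[C@@H]2CO[C@@H]3c2cc(OC)c(O[C@H](CO[Si](C)(C)C(C)(C)C)[C@H](O)c4ccc(OCc5ccccc5)c(OC)c4)c(OC)c2)ccc1OCc1ccccc1
F4 | step 13 | (R)-1-(4-benzyloxy-3-methoxyphenyl)-3-[(tert-butyldimethylsilyl)oxy]-2-{4-[(1S,3aR,4S,6aR)-4-(4-benzyloxy-3-methoxyphenyl)tetrahydro-1H,3H-furo[3,4-c]furan-1-yl]-2,6-dimethoxyphenoxy}propan-1-one | COc1cc([C@H]2OC[C@H]3[C@@H]2CO[C@@H]3c2cc(OC)c(O[C@H](CO[Si](C)(C)C(C)(C)C)C(=O)c4ccc(OCc5ccccc5)c(OC)c4)c(OC)c2)ccc1OCc1ccccc1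
F5 | step 13 | (1S,2R)-3-[(tert-butyldimethylsilyl)oxy] erythro alcohol (primary silyl ether of 19) | COc1cc([C@H]2OC[C@H]3[C@@H]2CO[C@@H]3c2cc(OC)c(O[C@H](CO[Si](C)(C)C(C)(C)C)[C@@H](O)c4ccc(OCc5ccccc5)c(OC)c4)c(OC)c2)ccc1OCc1ccccc1
F6 | step 3 | (S)-1-[4-(allyloxy)-3,5-dimethoxyphenyl]prop-2-en-1-ol | COc1cc(cc(OC)c1OCC=C)[C@@H](O)C=C
F7 | step 3 | (R)-1-[4-(allyloxy)-3,5-dimethoxyphenyl]prop-2-en-1-yl acetate | COc1cc(cc(OC)c1OCC=C)[C@H](OC(C)=O)C=C
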